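## Structural features

The target is a flavone. Benzo ring A carries oxygen at C5 and C7 and is fused through C4a–C8a to the 4-pyranone ring C; aryl ring B is attached by the single bond C2–C1'. The molecule has no stereocentre, so none stand next to each other; the only stereocentres on the way are the two bridgeheads of the transient adduct 9, and they vanish on aromatisation. Four oxygen substituents must be told apart: a hydrogen sulfate on O7, a hydroxyl on O5 that is hydrogen-bonded to the C4 carbonyl, a free hydroxyl on O3' and a methyl ether on O4'. The aryl O-sulfate monoester is the fragile group, because acid hydrolyses it and it is safe only as its salt in base; C2 of ring C is also open to attack by hard nucleophiles such as alkoxides. The real difficulty is therefore not the skeleton but placing one sulfate on O7 in the presence of O5–H and O3'–H, together with the ring B pattern of hydroxyl at C3' and methyl ether at C4'. The key step exploits this ortho pair: C3'–OH and C4'–OMe correspond to the bridge oxygen and the methoxy group of the adduct between a 3-methoxyfuran and an alkyne on C2 of ring C, so ring B is built with O3' as the only unprotected hydroxyl while O5 and O7 stay benzylated.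

## Logic of the disconnections

**14 from 12 (through 13).** The O7–S bond is cut, and the acetyl group is put back on O3'. The sulfate goes on last because it is the most fragile and most polar group; what remains is a neutral diphenol that can be purified on silica. The forward step must sulfate O7 and neither O5 nor O3'. O5 is deactivated by its hydrogen bond, O3' has to be capped, and the cap must come off in base, where an aryl sulfate anion is stable.

**12 from 11.** The two benzylic C–O bonds on O5 and O7 are cut. Both ring A oxygens are released together, and only after O3' has been capped, so ring A and ring B hydroxyls never have to be distinguished by reactivity alone. The forward hydrogenolysis must leave the C2=C3 bond of ring C, the aryl acetate and the methyl ether untouched.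

**11 from 10.** The O3'–acyl bond is cut. 10 has a single free hydroxyl, so the acylation needs no selectivity. The gain is that the difference between O3' and the ring A oxygens, created in the key step, is stored in two orthogonal protecting groups.

**10 from 7 and 8 (through 9).** The bonds C2'–C3' and C1'–C6' are cut, and the bridge bond C6'–O is formally restored. Atom mapping shows the plan is self-consistent: C1' and C2' are the internal and terminal alkyne carbons of 7, and C3', C4', C5' and C6' are C2, C3, C4 and C5 of 8. The methoxy carbon therefore lies para to C1' and the bridge oxygen stays on C3'. The gain is large: ring B with both its oxygens comes from 8, a commercial furan, and the 3'-hydroxyl is born free without a protecting-group step. The demand is heavy: the alkyne must be electrophilic enough, the addition must take one orientation, and the bridge must open in one direction.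

**7 from 6.** The triple bond is cut between its two carbons, which removes the terminal carbon (the future C2'). A one-carbon homologation of an aldehyde is the shortest way to a terminal alkyne on C2 of ring C, a position not easily reached by cross-coupling. The forward step must not add a nucleophile to C2 of ring C or to the new enynone.

**6 from 5.** No skeletal bond is cut; the formyl group is traced back to the ethoxycarbonyl group. The reduction must stop at the aldehyde and must not touch the C4 carbonyl.

**5 from 4.** The two benzylic C–O bonds at O5 and O7 are cut again, now to reveal the diphenol ester. Benzyl ethers are kept on both oxygens of 7 for three reasons: they survive hydride reduction, the basic alcoholic medium of the homologation, heat and mild acid; they leave ring A without acidic protons that would destroy 8; and they fall together later. The price is a less electrophilic alkyne. The forward step must alkylate the hydrogen-bonded O5 as well as O7.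

**4 from 1 and 2 (through 3).** The bonds C2–C3 and O1–C2 of ring C are cut. This leads back to an acetophenone that holds ring A with all its oxygens and to a two-carbon diester that supplies C2 and the carboxylate handle. Since 1 is symmetrical, either ortho hydroxyl closes the ring to the same product. The forward step needs C-acylation of the methyl ketone beside three free phenols, which costs excess base, followed by acid-mediated ring closure.

## Other disconnections considered

**Alternative 1:** The cut goes through ring C at C3–C4 and C8a–O1.
- **Forward step:** the lithium enolate of 1-[3-(benzyloxy)-4-methoxyphenyl]ethanone A1 is C-acylated by 2,4,6-trifluorobenzoyl chloride A2. The enolate oxygen of the acylation product then displaces an ortho fluoride, giving 2-[3-(benzyloxy)-4-methoxyphenyl]-5,7-difluorochromen-4-one A3 in one pot.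
- **In favour:** both fragments are simple, ring B arrives with its substitution pattern fixed and O3' already benzylated, and the flavone core is reached in one operation against five steps to 10. On step economy up to the flavone and on the regiochemistry of ring B this plan is the better one.
- **Against, here:** ring A arrives with fluorine where oxygen is needed. Two C–F bonds must still be exchanged for oxygen by nucleophilic aromatic substitution, and C5 must be told from C7 because only O7 carries the sulfate. Both fluorides are activated by the C4 carbonyl (C7 para, C5 ortho), so the order of substitution is not secure. The alkoxides needed can also attack C2 of ring C, and O-acylation of the enolate is a further leak.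
- **Comparison:** if substitution at C7 could be made to precede that at C5, the two oxygens would come out differentiated, which would be an advantage over the chosen plan; that selectivity cannot be counted on. On mechanism the two plans are equal: each forms two bonds and one ring without a stereochemical issue. The chosen plan carries its risk in the key step, this alternative in the steps after it.

**Alternative 2:** The cut removes ring A at C8–C8a, C7–C8, C5–C6 and C4a–C5.
- **Forward step:** a photochemical benzannulation of the Danheiser type. The diazo ketone 6-[3-(benzyloxy)-4-methoxyphenyl]-2-(diazoacetyl)-4H-pyran-4-one A4 is irradiated with (triisopropylsilyloxy)acetylene A5. Wolff rearrangement, ketene–alkyne (2+2) addition, four-electron ring opening and six-electron ring closure give 2-[3-(benzyloxy)-4-methoxyphenyl]-5-hydroxy-7-(triisopropylsilyloxy)chromen-4-one A6 after tautomerisation.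
- **In favour:** the three oxygens come out fully differentiated: O5 as the hydrogen-bonded hydroxyl, O7 as a silyl ether, O3' as a benzyl ether. The endgame would be desilylation, sulfation and hydrogenolysis, with no acetate and no reliance on the hydrogen bond alone. On protecting-group logic this is better than the chosen plan, and four skeletal bonds are formed in one step against two.
- **Against, here:** A4 needs an aryl-substituted pyranone carboxylic acid and a diazomethane-type reagent. A5 must be prepared and is moisture-sensitive. The step is photochemical, and the double bond that takes part in the ring closure belongs to a vinylogous ester, an untested partner.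
- **Comparison:** the regiochemistry (alkyne oxygen at C7, ketene carbon at C5) is as well defined by mechanism as that of the chosen key step, so on that point the two are equal. On step economy the chosen plan should be shorter up to the key step (four steps to 7). It also uses cheaper materials and ordinary glassware; the alternative gives the cleaner endgame.

**Alternative 3:** The cut goes through ring C at C4a–C4, C4–C3 and O1–C2.
- **Forward step:** 2-iodo-3,5-bis(methoxymethoxy)phenol A7, 2-(benzyloxy)-4-ethynyl-1-methoxybenzene A8 and carbon monoxide A9 are joined under palladium catalysis in a secondary amine. The phenol oxygen then closes ring C in the 6-endo mode to give 2-[3-(benzyloxy)-4-methoxyphenyl]-5,7-bis(methoxymethoxy)chromen-4-one A10.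
- **In favour:** it is the most convergent of the four plans and a known way to flavones. A10 carries acetals on O5 and O7 and a benzyl group on O3', so acid, sulfation and hydrogenolysis would finish the synthesis in three steps without a basic step. In convergence and in the endgame it is at least the equal of the chosen plan and probably better.
- **Against, here:** A7 is not a commodity. A symmetrical triphenol precursor must be desymmetrised, with two hydroxyls protected, one left free and one iodine placed next to the free one. Its C–I bond is flanked on both sides and hindered. Closure in the 5-exo mode to the benzofuranone isomer competes with the 6-endo closure, and A9 must be handled under pressure. A8 also needs about two steps from a commercial benzaldehyde.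
- **Comparison:** the longest linear sequence is about the same as in the chosen plan. The chosen plan makes its ring A precursor from two commodity chemicals and frees O3' in the ring-forming step; its disadvantage against this alternative is the untested dienophile.

Key step: step 5

Remark on the chemistry: the target is taken as the free hydrogen sulfate as drawn; because aryl hydrogen sulfates hydrolyse in acid, it would be carried and purified as its potassium salt and set free only at the end by cold cation exchange.

## Route

Step 1
Reactants: 1 2,4,6-trihydroxyacetophenone; 2 diethyl oxalate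
Product: 4 ethyl 5,7-dihydroxy-4-oxo-4H-chromene-2-carboxylate, via diketo ester 3 (not isolated)
Conditions: NaOEt (5 equiv), 2 (3 equiv), EtOH, reflux; then conc. HCl, EtOH, reflux
Reagents that add atoms: none
Why: Crossed Claisen condensation: the enolate of the acetyl group of 1 (as its polyanion) is C-acylated by the non-enolisable diester 2 to give 3, and acid then closes ring C by addition of an ortho hydroxyl to the α-keto ester carbonyl and loss of water (the classical chromone-2-carboxylate synthesis). Because 1 is symmetrical, both ortho hydroxyls give the same chromone, and the other one ends as the hydrogen-bonded 5-OH.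

Step 2
Reactants: 4 ethyl 5,7-dihydroxy-4-oxo-4H-chromene-2-carboxylate
Product: 5 ethyl 5,7-bis(benzyloxy)-4-oxo-4H-chromene-2-carboxylate
Conditions: BnBr (2.6 equiv), K2CO3 (3 equiv), n-Bu4NI (cat.), dry DMF, 60 °C
Reagents that add atoms: benzyl bromide, BrCc1ccccc1
Why: Williamson ether synthesis: the acidic 7-OH is alkylated first, and the hydrogen-bonded 5-OH follows with excess benzyl bromide, iodide catalysis and gentle heating in DMF. The ethyl ester is stable to dry carbonate, and both ethers fall later in one hydrogenolysis.

Step 3
Reactants: 5 ethyl 5,7-bis(benzyloxy)-4-oxo-4H-chromene-2-carboxylate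
Product: 6 5,7-bis(benzyloxy)-4-oxo-4H-chromene-2-carbaldehyde
Conditions: i-Bu2AlH (1.15 equiv), CH2Cl2, −78 °C; MeOH quench, aq. KNaC4H4O6
Reagents that add atoms: none
Why: Partial reduction of an ester with i-Bu2AlH at −78 °C: the tetrahedral aluminium hemiacetal is held by chelation to the ring oxygen O1 and releases the aldehyde only on work-up. The C4 carbonyl is a vinylogous ester further deactivated by the donors on O5 and O7 and should not compete at this temperature.

Step 4
Reactants: 6 5,7-bis(benzyloxy)-4-oxo-4H-chromene-2-carbaldehyde
Product: 7 5,7-bis(benzyloxy)-2-ethynyl-4H-chromen-4-one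
Conditions: MeC(O)C(N2)P(O)(OMe)2 (1.2 equiv), K2CO3 (2 equiv), MeOH/THF, 0 °C, short reaction time; aq. NH4Cl
Reagents that add atoms: dimethyl (1-diazo-2-oxopropyl)phosphonate, CC(=O)C(=[N+]=[N-])P(=O)(OC)OC
Why: Ohira–Bestmann modification of the Seyferth–Gilbert homologation: methanolysis of the acetyl group liberates the diazomethylphosphonate anion, which converts the non-enolisable, very electrophilic aldehyde into the terminal alkyne by olefination, loss of N2 and 1,2-hydrogen shift. Low temperature, a small excess of reagent and a buffered quench limit exposure of the pyranone and of the new enynone to methoxide.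

Step 5
Reactants: 7 5,7-bis(benzyloxy)-2-ethynyl-4H-chromen-4-one; 8 3-methoxyfuran
Product: 10 5,7-bis(benzyloxy)-2-(3-hydroxy-4-methoxyphenyl)-4H-chromen-4-one, via oxanorbornadiene cycloadduct 9 (not isolated)
Conditions: 8 (3 equiv), toluene, 80 °C, sealed tube (ZnI2 0.2 equiv or 12 kbar if slow); evaporate; camphorsulfonic acid (0.1 equiv), dry CH2Cl2, rt
Reagents that add atoms: none
Why: Normal-demand Diels–Alder addition of the electron-rich furan 8 to the alkyne of 7, which ends a vinylogous ynone (O=C4–C3=C2–C≡C); the closest known reaction type is the addition of 3-alkoxyfurans to propiolates, ynones and acetylenedicarboxylates followed by acid isomerisation of the 7-oxanorbornadiene to a phenol. The largest HOMO coefficient of 8 lies on its C2 and the largest LUMO coefficient of the dienophile on the terminal alkyne carbon, so these two join first in an asynchronous transition state (C3'–C2'), and furan C5 joins the internal alkyne carbon (C6'–C1'); this 'para' orientation places the methoxy carbon opposite C1'. Ring B is thus closed by a (4+2) cycloaddition that forms both skeletal bonds in one event, and the only other ring formed, the oxygen bridge of 9, is opened again in the same flask. Anhydrous acid protonates the bridge oxygen, and the C6'–O bond, remote from the methoxy carbon, ionises because the resulting allyl cation carries the methoxy group on its far end (C4'), whereas ionisation of C3'–O would place the methoxy group on the central, non-stabilising carbon. Loss of the proton on C3' then aromatises ring B with the bridge oxygen as 3'-OH next to 4'-OMe, an isomerisation in which no atom is lost. The two bridgehead stereocentres of 9 form as a racemic pair and are destroyed on aromatisation, so no stereocontrol is needed. The selectivities required are one orientation of addition and one direction of opening, and the 3-methoxy group secures both; water is kept out of the acid step so that the enol ether is not hydrolysed to a ketone, which would lead on to a demethylated catechol. The benzyl ethers keep ring A free of acidic protons that would destroy 8, at the price of a less electrophilic alkyne, which is why heat, ZnI2 or pressure are provided for.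

Step 6
Reactants: 10 5,7-bis(benzyloxy)-2-(3-hydroxy-4-methoxyphenyl)-4H-chromen-4-one
Product: 11 5-[5,7-bis(benzyloxy)-4-oxo-4H-chromen-2-yl]-2-methoxyphenyl acetate
Conditions: Ac2O (1.5 equiv), pyridine, DMAP (cat.), CH2Cl2, 0 °C → rt
Reagents that add atoms: acetic anhydride, CC(=O)OC(C)=O
Why: DMAP-catalysed O-acylation of the only free hydroxyl of 10; the acetate is stable to hydrogenolysis and to the sulfation and is removed by base, the one medium in which an aryl sulfate is safe.

Step 7
Reactants: 11 5-[5,7-bis(benzyloxy)-4-oxo-4H-chromen-2-yl]-2-methoxyphenyl acetate
Product: 12 5-(5,7-dihydroxy-4-oxo-4H-chromen-2-yl)-2-methoxyphenyl acetate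
Conditions: H2 (1 atm), 10% Pd/C, EtOAc/THF, rt
Reagents that add atoms: none
Why: Hydrogenolysis of two benzyl aryl ethers over Pd/C; the C2=C3 bond of ring C is part of the pyranone and should not be reduced at 1 atm, and the aryl acetate and the methyl ether are inert in an aprotic solvent. The product has O7–H as its only hydroxyl that is not hydrogen-bonded.

Step 8
Reactants: 12 5-(5,7-dihydroxy-4-oxo-4H-chromen-2-yl)-2-methoxyphenyl acetate
Product: 14 luteolin 4'-methyl ether 7-sulfate [5-hydroxy-2-(3-hydroxy-4-methoxyphenyl)-4-oxo-4H-chromen-7-yl hydrogen sulfate], via 3'-O-acetyl 7-sulfate pyridinium salt 13 (not isolated)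
Conditions: SO3·pyridine (2 equiv), pyridine, 0 °C → rt; MeOH quench; then K2CO3, MeOH, 0 °C → rt; C18 desalting; Dowex 50W (H+ form), H2O, 0 °C, lyophilise
Reagents that add atoms: sulfur trioxide–pyridine complex, [O-]S(=O)(=O)[n+]1ccccc1
Why: O-Sulfation with the SO3–pyridine complex takes place at the acidic, unhindered 7-OH, while the 5-OH is held in a hydrogen bond to the C4 carbonyl and O3' is blocked as its acetate, giving 13. Excess reagent is destroyed with methanol before base is added, so that the hydroxyl freed on O3' by carbonate-mediated transesterification cannot be sulfated; the aryl sulfate anion is inert to carbonate. Brief contact with a cold acidic resin exchanges potassium for a proton and should give 14 as the free hydrogen sulfate.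

## Compound list

1 | 2,4,6-trihydroxyacetophenone | CC(=O)c1c(O)cc(O)cc1O | starting material
2 | diethyl oxalate | CCOC(=O)C(=O)OCC | starting material
3 | ethyl 2,4-dioxo-4-(2,4,6-trihydroxyphenyl)butanoate | CCOC(=O)C(=O)CC(=O)c1c(O)cc(O)cc1O | intermediate
4 | ethyl 5,7-dihydroxy-4-oxo-4H-chromene-2-carboxylate | CCOC(=O)c1cc(=O)c2c(O)cc(O)cc2o1 | intermediate
5 | ethyl 5,7-bis(benzyloxy)-4-oxo-4H-chromene-2-carboxylate | CCOC(=O)c1cc(=O)c2c(OCc3ccccc3)cc(OCc3ccccc3)cc2o1 | intermediate
6 | 5,7-bis(benzyloxy)-4-oxo-4H-chromene-2-carbaldehyde | O=Cc1cc(=O)c2c(OCc3ccccc3)cc(OCc3ccccc3)cc2o1 | intermediate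
7 | 5,7-bis(benzyloxy)-2-ethynyl-4H-chromen-4-one | C#Cc1cc(=O)c2c(OCc3ccccc3)cc(OCc3ccccc3)cc2o1 | intermediate
8 | 3-methoxyfuran | COc1ccoc1 | starting material
9 | 5,7-bis(benzyloxy)-2-(5-methoxy-7-oxabicyclo[2.2.1]hepta-2,5-dien-2-yl)-4H-chromen-4-one (racemic, one enantiomer drawn; the two bridgeheads are the only stereocentres) | COC1=C[C@@H]2O[C@H]1C=C2c1cc(=O)c2c(OCc3ccccc3)cc(OCc3ccccc3)cc2o1 | intermediate
10 | 5,7-bis(benzyloxy)-2-(3-hydroxy-4-methoxyphenyl)-4H-chromen-4-one | COc1ccc(-c2cc(=O)c3c(OCc4ccccc4)cc(OCc4ccccc4)cc3o2)cc1O | intermediate
11 | 5-[5,7-bis(benzyloxy)-4-oxo-4H-chromen-2-yl]-2-methoxyphenyl acetate | COc1ccc(-c2cc(=O)c3c(OCc4ccccc4)cc(OCc4ccccc4)cc3o2)cc1OC(C)=O | intermediate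
12 | 5-(5,7-dihydroxy-4-oxo-4H-chromen-2-yl)-2-methoxyphenyl acetate | COc1ccc(-c2cc(=O)c3c(O)cc(O)cc3o2)cc1OC(C)=O | intermediate
13 | pyridinium 2-[3-(acetyloxy)-4-methoxyphenyl]-5-hydroxy-4-oxo-4H-chromen-7-yl sulfate | COc1ccc(-c2cc(=O)c3c(O)cc(OS(=O)(=O)[O-])cc3o2)cc1OC(C)=O.c1cc[nH+]cc1 | intermediate
14 | luteolin 4'-methyl ether 7-sulfate, 5-hydroxy-2-(3-hydroxy-4-methoxyphenyl)-4-oxo-4H-chromen-7-yl hydrogen sulfate | COc1ccc(-c2cc(=O)c3c(O)cc(OS(=O)(=O)O)cc3o2)cc1O | target

## Step count and least certain steps

Total step count: 8. Longest linear sequence: 8 steps (1 to 14); 8 enters at step 5.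

**Step 5 (key step)** is the least certain.
- What may go wrong: the cycloaddition may not proceed at a useful rate, because the alkyne is activated only through a vinylogous ester and two donor ethers on ring A. Under ZnI2 the addition may stop after the first bond, with proton loss giving conjugate addition of the furan instead of ring closure. Polymerisation of 8 by adventitious acid and hydrolysis of the enol ether of 9 before the bridge opens are further leaks.
- Fallback: ring B is brought in ready-made by a chalcone route that sets out from 1 and comes back at 10. 1 is benzylated on its two hydroxyls that are not hydrogen-bonded (benzyl bromide, K2CO3, acetone) to 1-[2,4-bis(benzyloxy)-6-hydroxyphenyl]ethanone F1. Claisen–Schmidt condensation with commercial 3-hydroxy-4-methoxybenzaldehyde (KOH, EtOH) gives (E)-1-[2,4-bis(benzyloxy)-6-hydroxyphenyl]-3-(3-hydroxy-4-methoxyphenyl)prop-2-en-1-one F2. Oxidative ring closure with catalytic I2 in DMSO at about 120 °C should give 10, from which steps 6 to 8 follow unchanged.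

**Step 4.**
- What may go wrong: methoxide or methanol may add to C2 of ring C or to the terminal carbon of the new enynone, and the diazophosphonate may undergo dipolar cycloaddition to the electron-poor alkyne or to the C2=C3 bond.
- Fallback: it sets out from 6 and returns at 7 without a diazo compound or an alkoxide. Dibromo-olefination (CBr4, PPh3, CH2Cl2, 0 °C) gives 5,7-bis(benzyloxy)-2-(2,2-dibromoethenyl)-4H-chromen-4-one F3. Hydrogenolysis of the more accessible C–Br bond (n-Bu3SnH, Pd(PPh3)4 cat., toluene, rt) gives 5,7-bis(benzyloxy)-2-[(Z)-2-bromoethenyl]-4H-chromen-4-one F4. Anti elimination of HBr with n-Bu4NF·3H2O in DMF then gives 7.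

**Step 3.**
- What may go wrong: over-reduction to the primary alcohol, or hydride attack on the pyranone, if the aluminium hemiacetal collapses before the quench.
- Fallback: it sets out from 5 and returns at 6. The activated ester is reduced fully with NaBH4 (MeOH/THF, 0 °C) to 5,7-bis(benzyloxy)-2-(hydroxymethyl)-4H-chromen-4-one F5, and the alcohol is re-oxidised with MnO2 in CH2Cl2 (or Dess–Martin periodinane) to 6.

**Step 8.**
- What may go wrong: incomplete discrimination between O7 and O5 with excess reagent, sulfation of O3' if reagent survives into the basic stage, and acid-catalysed loss of the sulfate during cation exchange or concentration of the free acid.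
- Fallback: it sets out from 12 and returns at 14. O7 is converted with 2,2,2-trichloroethyl chlorosulfate (Et3N, DMAP, THF) into the neutral mixed diester 5-(5-hydroxy-4-oxo-7-{[(2,2,2-trichloroethoxy)sulfonyl]oxy}-4H-chromen-2-yl)-2-methoxyphenyl acetate F6, which can be purified on silica and its regiochemistry checked. Zn and HCO2NH4 in MeOH then remove the trichloroethyl group, K2CO3 in MeOH removes the acetate, and the salt is converted to 14 as in the main route.

**Step 1.**
- What may go wrong: low conversion in the Claisen condensation, because the polyanion of the unprotected triphenol is poorly soluble and weakly nucleophilic at carbon, and O-acylation by the oxalate.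
- Fallback: it sets out from 1 and returns at 5, bypassing 4 and step 2. 1 is benzylated first to 1-[2,4-bis(benzyloxy)-6-hydroxyphenyl]ethanone F1 (as in the fallback to step 5). Claisen condensation of this monophenol with 2 (NaOEt, EtOH/THF) gives ethyl 4-[2,4-bis(benzyloxy)-6-hydroxyphenyl]-2,4-dioxobutanoate F7, and ring closure with catalytic p-TsOH in warm toluene gives 5.

## Further compounds

F1 | step 5 | 1-[2,4-bis(benzyloxy)-6-hydroxyphenyl]ethanone | CC(=O)c1c(O)cc(OCc2ccccc2)cc1OCc1ccccc1
F2 | step 5 | (E)-1-[2,4-bis(benzyloxy)-6-hydroxyphenyl]-3-(3-hydroxy-4-methoxyphenyl)prop-2-en-1-one | COc1ccc(/C=C/C(=O)c2c(O)cc(OCc3ccccc3)cc2OCc2ccccc2)cc1O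
F3 | step 4 | 5,7-bis(benzyloxy)-2-(2,2-dibromoethenyl)-4H-chromen-4-one | BrC(Br)=Cc1cc(=O)c2c(OCc3ccccc3)cc(OCc3ccccc3)cc2o1
F4 | step 4 | 5,7-bis(benzyloxy)-2-[(Z)-2-bromoethenyl]-4H-chromen-4-one | Br/C=C\c1cc(=O)c2c(OCc3ccccc3)cc(OCc3ccccc3)cc2o1
F5 | step 3 | 5,7-bis(benzyloxy)-2-(hydroxymethyl)-4H-chromen-4-one | OCc1cc(=O)c2c(OCc3ccccc3)cc(OCc3ccccc3)cc2o1
F6 | step 8 | 5-(5-hydroxy-4-oxo-7-{[(2,2,2-trichloroethoxy)sulfonyl]oxy}-4H-chromen-2-yl)-2-methoxyphenyl acetate | COc1ccc(-c2cc(=O)c3c(O)cc(OS(=O)(=O)OCC(Cl)(Cl)Cl)cc3o2)cc1OC(C)=O
F7 | step 1 | ethyl 4-[2,4-bis(benzyloxy)-6-hydroxyphenyl]-2,4-dioxobutanoate | CCOC(=O)C(=O)CC(=O)c1c(O)cc(OCc2ccccc2)cc1OCc1ccccc1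
A1 | alternative 1 | 1-[3-(benzyloxy)-4-methoxyphenyl]ethanone | CC(=O)c1ccc(OC)c(OCc2ccccc2)c1
A2 | alternative 1 | 2,4,6-trifluorobenzoyl chloride | O=C(Cl)c1c(F)cc(F)cc1F
A3 | alternative 1 | 2-[3-(benzyloxy)-4-methoxyphenyl]-5,7-difluorochromen-4-one | COc1ccc(-c2cc(=O)c3c(F)cc(F)cc3o2)cc1OCc1ccccc1
A4 | alternative 2 | 6-[3-(benzyloxy)-4-methoxyphenyl]-2-(diazoacetyl)-4H-pyran-4-one | COc1ccc(-c2cc(=O)cc(C(=O)C=[N+]=[N-])o2)cc1OCc1ccccc1
A5 | alternative 2 | (triisopropylsilyloxy)acetylene | C#CO[Si](C(C)C)(C(C)C)C(C)C
A6 | alternative 2 | 2-[3-(benzyloxy)-4-methoxyphenyl]-5-hydroxy-7-(triisopropylsilyloxy)chromen-4-one | COc1ccc(-c2cc(=O)c3c(O)cc(O[Si](C(C)C)(C(C)C)C(C)C)cc3o2)cc1OCc1ccccc1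
A7 | alternative 3 | 2-iodo-3,5-bis(methoxymethoxy)phenol | COCOc1cc(O)c(I)c(OCOC)c1
A8 | alternative 3 | 2-(benzyloxy)-4-ethynyl-1-methoxybenzene | C#Cc1ccc(OC)c(OCc2ccccc2)c1
A9 | alternative 3 | carbon monoxide | [C-]#[O+]
A10 | alternative 3 | 2-[3-(benzyloxy)-4-methoxyphenyl]-5,7-bis(methoxymethoxy)chromen-4-one | COCOc1cc(OCOC)c2c(=O)cc(-c3ccc(OC)c(OCc4ccccc4)c3)oc2c1
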